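The amber run at 3.00 min holds 53.5% of complex with four exchanged, while the grey run at the same time holds 19.3%, and what separates them is [incoming ligand], 2.3 M against 1.3 M. Two chemists read that gap differently, and the new flasks will test them.

| flask | starting complex | incoming ligand | remark | time |
|---|---|---|---|---|
| grey | 0.50 M | 1.3 M | run made earlier |  |
| amber | 0.50 M | 2.3 M | run made earlier |  |
| epsilon | 0.50 M | 2.00 M |  | 6.0 min |
| alpha | 0.50 M | 1.50 M |  | 6.0 min |
| beta | 0.50 M | 1.00 M |  | 6.0 min |

- grey (time / min: complex with four exchanged / %, complex with three exchanged / %): 0.417: 2.1, 4.3; 0.833: 5.0, 8.8; 1.33: 9.6, 11.5; 1.50: 10.9, 12.5; 2.00: 14.0, 14.2; 2.50: 16.3, 15.6; 3.00: 19.3, 17.0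
- amber (time / min: complex with four exchanged / %, complex with three exchanged / %): 0.167: 1.9, 3.3; 0.500: 11.4, 11.8; 0.833: 20.2, 16.8; 1.33: 29.0, 20.2; 2.00: 40.1, 21.1; 2.50: 47.3, 20.7; 3.00: 53.5, 19.6

(readings scatter by 0.3 percentage points)

* which of these holds the largest part of the starting complex at the end of epsilon (complex with three exchanged / complex with one exchanged / starting complex / complex with two exchanged / complex with four exchanged)
* which of these holds the largest part of the starting complex at the end of alpha (complex with three exchanged / complex with one exchanged / starting complex / complex with two exchanged / complex with four exchanged)
* which of these holds the largest part of the starting complex at the end of beta (complex with three exchanged / complex with one exchanged / starting complex / complex with two exchanged / complex with four exchanged)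
* final complex with four exchanged in epsilon, as a percentage of the starting complex charged



The first chemist made the forecast. This chemist sees a slow first exchange, quick second and third exchanges and a slower last one, rates roughly first order in ligand, and argues: “Each complex that reacts quickly consumes three ligands, so ligand runs out while starting complex remains.” The forecast therefore puts complex with four exchanged ahead in epsilon at 66%, complex with four exchanged ahead in alpha, and starting complex ahead in beta, with 27% of complex with four exchanged there.

The second chemist starts from the gap itself. Amber against grey gives 1.79 for the ligand order, an apparent reaction order: the logarithm of the ratio of complex with four exchanged in two flasks at one time, over the logarithm of their ratio of [incoming ligand]. That stands above first order, so this chemist expects a second slow exchange past the first, with material waiting in the middle. Beta is charged with 2.00 equivalents of ligand, so complex with two exchanged should lead there.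

Complex with four exchanged in grey grew by a factor 1.77 when the time doubled from 1.50 min to 3.00 min. Assuming the same factor for the next doubling of time, this chemist scales amber by the ligand order and by that factor and estimates 21.4% of complex with four exchanged in beta and 73.8% in epsilon.

The simulation gives 64.2% of complex with four exchanged for epsilon, and the leaders are complex with four exchanged in epsilon, complex with four exchanged in alpha and complex with two exchanged in beta. The steps are these:

    leaving ligand + starting complex → side product (k = 0.358 /M/min)
    complex with one exchanged + incoming ligand ⇌ leaving ligand + complex with two exchanged (K = 1.30, k = 5.25 /M/min)
    leaving ligand → by-product carried off (k = 1.52 /min)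
    starting complex + incoming ligand ⇌ leaving ligand + complex with one exchanged (K = 0.820, k = 4.91 /M/min)
    complex with two exchanged + incoming ligand ⇌ leaving ligand + complex with three exchanged (K = 0.542, k = 0.961 /M/min)
    complex with three exchanged + incoming ligand ⇌ leaving ligand + complex with four exchanged (K = 0.500, k = 8.11 /M/min)

In epsilon and alpha the forecast's leaders stand, and for epsilon its 66% lies close to 64.2%, where the second chemist's estimate of 73.8% ran high. In beta the forecast's leader falls and the second chemist's stands, with 38.8% of complex with two exchanged against 10.7% of starting complex. Between epsilon and beta at 6.0 min the ligand order is 2.16, above the amber-grey reading. Carried from epsilon to a neighbour flask that differs from it in holding 1.2 M of incoming ligand, the amber-grey order gives 25.8% of complex with four exchanged. That neighbour gives 22.9%, and complex with two exchanged leads it with 36.3%.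

The readings were generated by integration from invented constants; noise was put on by code.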